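**Retrosynthetic overview**
- The target comes from hydrogenolysis of its 5,7,3'-tri-O-benzyl ether. Rings A and B are bought as benzene rings. Ring C is the only ring built, and it is closed last but one.
- Ring C is closed by acid-induced attack of the one free ortho phenol on a β-keto dimethyl acetal, followed by loss of MeOH.
- The β-keto acetal comes from an (E)-chalcone by an oxidative 1,2-aryl shift with Tl(NO3)3 in MeOH.
- The chalcone comes from a Claisen–Schmidt aldol condensation of a penta-oxygenated ring A acetophenone with the ring B aldehyde. This is the fragment-joining C–C bond.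
- The ring A ketone comes from 2,3,4-trihydroxybenzaldehyde by two rounds of Baeyer–Villiger oxidation and ortho-formylation that walk oxygen round the ring. The ring B aldehyde comes from 5-bromovanillin.

Assumption: the target has no stereocentre and no stereogenic axis, so it is achiral. The sp3 stereocentres that appear on the way are racemic and are erased again.

**Step 1**
Reactants: 1 2,3,4-trihydroxybenzaldehyde
Product: 2 2-hydroxy-3,4-bis(methoxymethoxy)benzaldehyde
Conditions: MOMCl (2.2 equiv), K2CO3 (3 equiv), acetone, 0 °C to rt, N2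
Reagents that add atoms: chloromethyl methyl ether (MOMCl), COCCl
Why: In this Williamson-type O-alkylation the 4-OH and 3-OH phenoxides react while the 2-OH, held in a hydrogen bond to the aldehyde, stays free, and the two MOM-bearing oxygens later become O1 and 8-OH.

**Step 2**
Reactants: 2 2-hydroxy-3,4-bis(methoxymethoxy)benzaldehyde
Product: 3 2-(benzyloxy)-3,4-bis(methoxymethoxy)benzaldehyde
Conditions: BnBr (1.2 equiv), K2CO3 (2 equiv), DMF, 60 °C
Reagents that add atoms: benzyl bromide, BrCc1ccccc1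
Why: This Williamson ether synthesis works because warm K2CO3/DMF breaks the chelate of the last phenol, and the MOM acetals and the aldehyde are inert to the base.

**Step 3**
Reactants: 3 2-(benzyloxy)-3,4-bis(methoxymethoxy)benzaldehyde
Product: 5 2-(benzyloxy)-3,4-bis(methoxymethoxy)phenol, via aryl formate 4 (not isolated)
Conditions: mCPBA (1.3 equiv), CH2Cl2, 0 °C to rt; aq Na2S2O3/NaHCO3 wash; then K2CO3 (0.2 equiv), MeOH, rt
Reagents that add atoms: 3-chloroperbenzoic acid (mCPBA), O=C(OO)c1cccc(Cl)c1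
Why: In this Baeyer–Villiger (Dakin-type) oxidation the aryl group, with ortho and para oxygen donors, migrates in preference to hydrogen, and mild methanolysis of the formate frees a unique phenol without touching MOM or benzyl.

**Step 4**
Reactants: 5 2-(benzyloxy)-3,4-bis(methoxymethoxy)phenol
Product: 7 3-(benzyloxy)-2-hydroxy-4,5-bis(methoxymethoxy)benzaldehyde, via salicyl alcohol 6 (not isolated)
Conditions: MgCl2 (2 equiv), Et3N (4 equiv), paraformaldehyde (7 equiv), THF, reflux; dilute HCl work-up at 0 °C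
Reagents that add atoms: paraformaldehyde, reacting as formaldehyde, C=O
Why: In this Casnati–Skattebøl ortho-formylation the magnesium phenoxide delivers formaldehyde only to the single free ortho carbon, and a second formaldehyde oxidises the salicyl alcohol by Oppenauer-type hydride transfer.

**Step 5**
Reactants: 7 3-(benzyloxy)-2-hydroxy-4,5-bis(methoxymethoxy)benzaldehyde
Product: 8 3-(benzyloxy)-2-methoxy-4,5-bis(methoxymethoxy)benzaldehyde
Conditions: MeI (1.5 equiv), K2CO3 (2 equiv), DMF, rt to 40 °C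
Reagents that add atoms: iodomethane, CI
Why: This Williamson methylation of the only free phenol installs the future 6-OMe at an unambiguous position.

**Step 6**
Reactants: 8 3-(benzyloxy)-2-methoxy-4,5-bis(methoxymethoxy)benzaldehyde
Product: 10 3-(benzyloxy)-2-methoxy-4,5-bis(methoxymethoxy)phenol, via aryl formate 9 (not isolated)
Conditions: mCPBA (1.3 equiv), CH2Cl2, 0 °C to rt; aq Na2S2O3/NaHCO3 wash; then K2CO3 (0.2 equiv), MeOH, rt
Reagents that add atoms: 3-chloroperbenzoic acid (mCPBA), O=C(OO)c1cccc(Cl)c1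
Why: In this second Baeyer–Villiger oxidation the ortho-OMe and para-OMOM donors secure aryl migration, and formate methanolysis gives the fifth ring oxygen as a unique phenol.

**Step 7**
Reactants: 10 3-(benzyloxy)-2-methoxy-4,5-bis(methoxymethoxy)phenol
Product: 12 4-(benzyloxy)-2-hydroxy-3-methoxy-5,6-bis(methoxymethoxy)benzaldehyde, via salicyl alcohol 11 (not isolated)
Conditions: MgCl2 (2 equiv), Et3N (4 equiv), paraformaldehyde (8 equiv), THF, reflux; dilute HCl work-up at 0 °C
Reagents that add atoms: paraformaldehyde, reacting as formaldehyde, C=O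
Why: This Casnati–Skattebøl ortho-formylation has no regiochemical choice, because the last free ring carbon is also the only free position ortho to the phenoxide.

**Step 8**
Reactants: 12 4-(benzyloxy)-2-hydroxy-3-methoxy-5,6-bis(methoxymethoxy)benzaldehyde
Product: 13 2,4-bis(benzyloxy)-3-methoxy-5,6-bis(methoxymethoxy)benzaldehyde
Conditions: BnBr (1.3 equiv), K2CO3 (2 equiv), DMF, 60 °C
Reagents that add atoms: benzyl bromide, BrCc1ccccc1
Why: This Williamson benzylation caps the future 5-OH with an acid-stable group, so the two oxygens ortho to the carbonyl carbon are now different (Bn and MOM).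

**Step 9**
Reactants: 13 2,4-bis(benzyloxy)-3-methoxy-5,6-bis(methoxymethoxy)benzaldehyde
Product: 14 rac-1-[2,4-bis(benzyloxy)-3-methoxy-5,6-bis(methoxymethoxy)phenyl]ethan-1-ol
Conditions: MeMgBr (1.5 equiv), THF, 0 °C; aq work-up
Reagents that add atoms: methylmagnesium bromide, C[Mg]Br
Why: This Grignard 1,2-addition to a non-enolisable aldehyde tolerates all the ethers, and the new carbinol stereocentre is racemic and is removed in step 10.

**Step 10**
Reactants: 14 rac-1-[2,4-bis(benzyloxy)-3-methoxy-5,6-bis(methoxymethoxy)phenyl]ethan-1-ol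
Product: 15 1-[2,4-bis(benzyloxy)-3-methoxy-5,6-bis(methoxymethoxy)phenyl]ethan-1-one
Conditions: Dess–Martin periodinane (1.3 equiv), CH2Cl2, 0 °C to rt
Reagents that add atoms: none
Why: The Dess–Martin oxidation converts the hindered benzylic alcohol into the methyl ketone under near-neutral conditions that spare MOM, benzyl and the electron-rich ring.

**Step 11**
Reactants: 16 5-bromovanillin (3-bromo-4-hydroxy-5-methoxybenzaldehyde)
Product: 17 3,4-dihydroxy-5-methoxybenzaldehyde
Conditions: NaOH (aq, 7 equiv), Cu powder (cat.), reflux, 24 h, N2; then HCl to pH 2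
Reagents that add atoms: sodium hydroxide, [Na+].[OH-]
Why: This copper-catalysed Ullmann-type hydroxylation of the aryl bromide is clean because the aldehyde is protected from Cannizzaro reaction by conjugation with the para phenoxide.

**Step 12**
Reactants: 17 3,4-dihydroxy-5-methoxybenzaldehyde
Product: 18 3-hydroxy-4,5-dimethoxybenzaldehyde
Conditions: MeI (1.05 equiv), Li2CO3 (1.2 equiv), DMF, 45 °C
Reagents that add atoms: iodomethane, CI
Why: This Williamson methylation is chemoselective because the weak base ionises only the more acidic 4-OH (para to the aldehyde), so that oxygen alone is methylated.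

**Step 13**
Reactants: 18 3-hydroxy-4,5-dimethoxybenzaldehyde
Product: 19 3-(benzyloxy)-4,5-dimethoxybenzaldehyde
Conditions: BnBr (1.2 equiv), K2CO3 (2 equiv), DMF, rt
Reagents that add atoms: benzyl bromide, BrCc1ccccc1
Why: This Williamson benzylation masks the remaining phenol against base and against the later oxidant.

**Step 14**
Reactants: 15 1-[2,4-bis(benzyloxy)-3-methoxy-5,6-bis(methoxymethoxy)phenyl]ethan-1-one; 19 3-(benzyloxy)-4,5-dimethoxybenzaldehyde
Product: 21 (E)-3-[3-(benzyloxy)-4,5-dimethoxyphenyl]-1-[2,4-bis(benzyloxy)-3-methoxy-5,6-bis(methoxymethoxy)phenyl]prop-2-en-1-one, via aldol adduct 20 (not isolated)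
Conditions: KOH (50% aq), EtOH–THF, rt, 36 h
Reagents that add atoms: none
Why: In this Claisen–Schmidt crossed aldol condensation only 15 can enolise and only 19 is an aldehyde, and E1cB dehydration erases the racemic carbinol centre of 20 to give the more stable (E)-enone.

**Step 15**
Reactants: 21 (E)-3-[3-(benzyloxy)-4,5-dimethoxyphenyl]-1-[2,4-bis(benzyloxy)-3-methoxy-5,6-bis(methoxymethoxy)phenyl]prop-2-en-1-one
Product: 22 rac-2-[3-(benzyloxy)-4,5-dimethoxyphenyl]-1-[2,4-bis(benzyloxy)-3-methoxy-5,6-bis(methoxymethoxy)phenyl]-3,3-dimethoxypropan-1-one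
Conditions: Tl(NO3)3·3H2O (1.1 equiv), MeOH–CH2Cl2 (4:1), 0 °C to rt, 3 h; filter TlNO3, aq NaHCO3 wash
Reagents that add atoms: methanol, CO
Why: In this oxidative 1,2-aryl rearrangement, methoxythallation of the enone and loss of monovalent thallium move electron-rich ring B from Cβ to Cα, no free phenol is present for trivalent thallium to oxidise, and the new stereocentre is racemic and is erased in step 16.

**Step 16**
Reactants: 22 rac-2-[3-(benzyloxy)-4,5-dimethoxyphenyl]-1-[2,4-bis(benzyloxy)-3-methoxy-5,6-bis(methoxymethoxy)phenyl]-3,3-dimethoxypropan-1-one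
Product: 25 5,7-bis(benzyloxy)-3-[3-(benzyloxy)-4,5-dimethoxyphenyl]-8-hydroxy-6-methoxy-4H-chromen-4-one, via catechol acetal 23 (not isolated), via 2-methoxyisoflavanone 24 (not isolated)
Conditions: conc. HCl (10% v/v), MeOH–THF, 55 °C, 2 h, Ar
Reagents that add atoms: none
Why: Acid-catalysed MOM methanolysis, transacetalisation and elimination of MeOH close ring C, and the regiochemistry is fixed because the freed phenol next to the ketone is the only ortho oxygen available while the other ortho oxygen stays benzylated.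

**Step 17**
Reactants: 25 5,7-bis(benzyloxy)-3-[3-(benzyloxy)-4,5-dimethoxyphenyl]-8-hydroxy-6-methoxy-4H-chromen-4-one
Product: 26 5,7,8,3'-tetrahydroxy-6,4',5'-trimethoxyisoflavone
Conditions: H2 (1 atm), 10% Pd/C, THF–MeOH, rt, about 3 h (TLC control); filter under Ar, crystallise from degassed aq MeOH
Reagents that add atoms: none
Why: Catalytic hydrogenolysis cleaves the three aryl benzyl ethers faster than the C2=C3 bond is reduced, and the neutral medium excludes demethylation and Wessely–Moser ring-opening isomerisation of the 5,7,8-trihydroxy-6-methoxy pattern.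

**Compound list**
1 | 2,3,4-trihydroxybenzaldehyde | O=Cc1ccc(O)c(O)c1O | starting material
2 | 2-hydroxy-3,4-bis(methoxymethoxy)benzaldehyde | O=Cc1ccc(OCOC)c(OCOC)c1O | intermediate
3 | 2-(benzyloxy)-3,4-bis(methoxymethoxy)benzaldehyde | O=Cc1ccc(OCOC)c(OCOC)c1OCc1ccccc1 | intermediate
4 | 2-(benzyloxy)-3,4-bis(methoxymethoxy)phenyl formate | O=COc1ccc(OCOC)c(OCOC)c1OCc1ccccc1 | intermediate
5 | 2-(benzyloxy)-3,4-bis(methoxymethoxy)phenol | Oc1ccc(OCOC)c(OCOC)c1OCc1ccccc1 | intermediate
6 | 2-(benzyloxy)-6-(hydroxymethyl)-3,4-bis(methoxymethoxy)phenol (formed as its magnesium salt, drawn neutral) | OCc1cc(OCOC)c(OCOC)c(OCc2ccccc2)c1O | intermediate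
7 | 3-(benzyloxy)-2-hydroxy-4,5-bis(methoxymethoxy)benzaldehyde | O=Cc1cc(OCOC)c(OCOC)c(OCc2ccccc2)c1O | intermediate
8 | 3-(benzyloxy)-2-methoxy-4,5-bis(methoxymethoxy)benzaldehyde | O=Cc1cc(OCOC)c(OCOC)c(OCc2ccccc2)c1OC | intermediate
9 | 3-(benzyloxy)-2-methoxy-4,5-bis(methoxymethoxy)phenyl formate | O=COc1cc(OCOC)c(OCOC)c(OCc2ccccc2)c1OC | intermediate
10 | 3-(benzyloxy)-2-methoxy-4,5-bis(methoxymethoxy)phenol | Oc1cc(OCOC)c(OCOC)c(OCc2ccccc2)c1OC | intermediate
11 | 3-(benzyloxy)-6-(hydroxymethyl)-2-methoxy-4,5-bis(methoxymethoxy)phenol (formed as its magnesium salt, drawn neutral) | OCc1c(O)c(OC)c(OCc2ccccc2)c(OCOC)c1OCOC | intermediate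
12 | 4-(benzyloxy)-2-hydroxy-3-methoxy-5,6-bis(methoxymethoxy)benzaldehyde | O=Cc1c(O)c(OC)c(OCc2ccccc2)c(OCOC)c1OCOC | intermediate
13 | 2,4-bis(benzyloxy)-3-methoxy-5,6-bis(methoxymethoxy)benzaldehyde | O=Cc1c(OCc2ccccc2)c(OC)c(OCc2ccccc2)c(OCOC)c1OCOC | intermediate
14 | rac-1-[2,4-bis(benzyloxy)-3-methoxy-5,6-bis(methoxymethoxy)phenyl]ethan-1-ol (racemate) | CC(O)c1c(OCc2ccccc2)c(OC)c(OCc2ccccc2)c(OCOC)c1OCOC | intermediate
15 | 1-[2,4-bis(benzyloxy)-3-methoxy-5,6-bis(methoxymethoxy)phenyl]ethan-1-one | CC(=O)c1c(OCc2ccccc2)c(OC)c(OCc2ccccc2)c(OCOC)c1OCOC | intermediate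
16 | 5-bromovanillin (3-bromo-4-hydroxy-5-methoxybenzaldehyde) | COc1cc(C=O)cc(Br)c1O | starting material
17 | 3,4-dihydroxy-5-methoxybenzaldehyde | COc1cc(C=O)cc(O)c1O | intermediate
18 | 3-hydroxy-4,5-dimethoxybenzaldehyde | COc1cc(C=O)cc(O)c1OC | intermediate
19 | 3-(benzyloxy)-4,5-dimethoxybenzaldehyde | COc1cc(C=O)cc(OCc2ccccc2)c1OC | intermediate
20 | rac-3-[3-(benzyloxy)-4,5-dimethoxyphenyl]-1-[2,4-bis(benzyloxy)-3-methoxy-5,6-bis(methoxymethoxy)phenyl]-3-hydroxypropan-1-one (racemate) | O=C(CC(O)c1cc(OC)c(OC)c(OCc2ccccc2)c1)c1c(OCc2ccccc2)c(OC)c(OCc2ccccc2)c(OCOC)c1OCOC | intermediate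
21 | (E)-3-[3-(benzyloxy)-4,5-dimethoxyphenyl]-1-[2,4-bis(benzyloxy)-3-methoxy-5,6-bis(methoxymethoxy)phenyl]prop-2-en-1-one | O=C(/C=C/c1cc(OC)c(OC)c(OCc2ccccc2)c1)c1c(OCc2ccccc2)c(OC)c(OCc2ccccc2)c(OCOC)c1OCOC | intermediate
22 | rac-2-[3-(benzyloxy)-4,5-dimethoxyphenyl]-1-[2,4-bis(benzyloxy)-3-methoxy-5,6-bis(methoxymethoxy)phenyl]-3,3-dimethoxypropan-1-one (racemate) | COC(OC)C(c1cc(OC)c(OC)c(OCc2ccccc2)c1)C(=O)c1c(OCc2ccccc2)c(OC)c(OCc2ccccc2)c(OCOC)c1OCOC | intermediate
23 | rac-2-[3-(benzyloxy)-4,5-dimethoxyphenyl]-1-[2,4-bis(benzyloxy)-5,6-dihydroxy-3-methoxyphenyl]-3,3-dimethoxypropan-1-one (racemate) | COC(OC)C(c1cc(OC)c(OC)c(OCc2ccccc2)c1)C(=O)c1c(OCc2ccccc2)c(OC)c(OCc2ccccc2)c(O)c1O | intermediate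
24 | 5,7-bis(benzyloxy)-3-[3-(benzyloxy)-4,5-dimethoxyphenyl]-8-hydroxy-2,6-dimethoxychroman-4-one (racemic mixture of diastereomers) | COC1Oc2c(O)c(OCc3ccccc3)c(OC)c(OCc3ccccc3)c2C(=O)C1c1cc(OC)c(OC)c(OCc2ccccc2)c1 | intermediate
25 | 5,7-bis(benzyloxy)-3-[3-(benzyloxy)-4,5-dimethoxyphenyl]-8-hydroxy-6-methoxy-4H-chromen-4-one | COc1cc(-c2coc3c(O)c(OCc4ccccc4)c(OC)c(OCc4ccccc4)c3c2=O)cc(OCc2ccccc2)c1OC | intermediate
26 | 5,7,8,3'-tetrahydroxy-6,4',5'-trimethoxyisoflavone (achiral) | COc1cc(-c2coc3c(O)c(O)c(OC)c(O)c3c2=O)cc(O)c1OC | target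

**Step count**
Total steps: 17. Longest linear sequence: 14 (steps 1–10, then 14–17). Steps 11–13 form the three-step ring B branch.

**Three steps most likely to fail**

1. **Step 15, the oxidative aryl shift.**
   - Risk: the nitric acid released can strip a MOM group too early, and trivalent thallium would then over-oxidise the freed para-alkoxyphenol. The twisted 4-OMe of ring B also slows the migration.
   - Fallback: it sets out from chalcone 21 and replaces the aryl shift by an acyl shift. Weitz–Scheffer epoxidation (30% H2O2, NaOH, MeOH–THF, 0 °C) gives the racemic trans-chalcone epoxide F1. BF3·OEt2 in CH2Cl2 at −20 °C opens it at the benzylic carbon and triggers a 1,2-aroyl migration to the α-formyl deoxybenzoin F2. The HCl/MeOH treatment of step 16 then removes the MOM groups and dehydrates, so the route is rejoined at 25.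

2. **Step 7, the second ortho-formylation.**
   - Risk: the reacting carbon is flanked by the phenoxide and an OMOM group. The reaction may stall, or MgCl2 may cleave the neighbouring MOM group.
   - Fallback: it sets out from phenol 10 and switches to organolithium chemistry. Benzylation (BnBr, K2CO3, DMF) gives 1,3-bis(benzyloxy)-2-methoxy-4,5-bis(methoxymethoxy)benzene F3. NBS in MeCN at 0 °C brominates the only free ring carbon to give the aryl bromide F4. Bromine–lithium exchange (n-BuLi, THF, −78 °C) gives the aryllithium F5, and a DMF quench delivers the aldehyde. The route is rejoined at 13, so step 8 is skipped.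

3. **Step 17, the final hydrogenolysis.**
   - Risk: C2=C3 can be over-reduced to the isoflavanone, and the electron-rich product can be oxidised by air to the 5,8-quinone during handling.
   - Fallback: it sets out from 25 and uses Lewis-acid cleavage instead of hydrogen. The conditions are BCl3 (6 equiv) with pentamethylbenzene (10 equiv) as benzyl cation trap in CH2Cl2 at −78 °C, followed by a MeOH quench under argon. The methyl ethers survive at this temperature. The route is rejoined at 26, and no new compound is made.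

**Further compounds**
F1 | step 15 | rac-trans-{3-[3-(benzyloxy)-4,5-dimethoxyphenyl]oxiran-2-yl}[2,4-bis(benzyloxy)-3-methoxy-5,6-bis(methoxymethoxy)phenyl]methanone (racemate, one enantiomer drawn) | O=C([C@@H]1O[C@H]1c1cc(OC)c(OC)c(OCc2ccccc2)c1)c1c(OCc2ccccc2)c(OC)c(OCc2ccccc2)c(OCOC)c1OCOC
F2 | step 15 | rac-2-[3-(benzyloxy)-4,5-dimethoxyphenyl]-3-[2,4-bis(benzyloxy)-3-methoxy-5,6-bis(methoxymethoxy)phenyl]-3-oxopropanal (enolisable) | O=CC(c1cc(OC)c(OC)c(OCc2ccccc2)c1)C(=O)c1c(OCc2ccccc2)c(OC)c(OCc2ccccc2)c(OCOC)c1OCOC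
F3 | step 7 | 1,3-bis(benzyloxy)-2-methoxy-4,5-bis(methoxymethoxy)benzene | COCOc1cc(OCc2ccccc2)c(OC)c(OCc2ccccc2)c1OCOC
F4 | step 7 | 1,3-bis(benzyloxy)-4-bromo-2-methoxy-5,6-bis(methoxymethoxy)benzene | COCOc1c(Br)c(OCc2ccccc2)c(OC)c(OCc2ccccc2)c1OCOC
F5 | step 7 | [2,4-bis(benzyloxy)-3-methoxy-5,6-bis(methoxymethoxy)phenyl]lithium | [Li]c1c(OCOC)c(OCOC)c(OCc2ccccc2)c(OC)c1OCc1ccccc1
F0 | step 17 | none | none
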